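The route rests on cutting the bond between aromatic C3a (the ring carbon flanked by the formyl-bearing C4 and the carboxyl-bearing C7a) and the hemiacylal carbon C3 of the five-membered lactone ring. Its precursor is an ortho-bromobenzoate whose ester oxygen already carries the future C3 as an O-PMB glyoxylic acid hemiacetal bearing a free carboxylic acid. One nickel/photoredox decarboxylative cyclisation forms the C3a–C3 bond, closes the lactone and sets C3 under ligand control as a stable PMB acetal. The step exploits that C3a, meta to both ring oxygens and ortho to two carbonyl carbons, is the electrophilic (halide-bearing) arene site, while C3 is a readily generated dioxygenated radical.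

Key step: step 11

Assumption: the hemiacylal carbon C3 of a free 3-hydroxyphthalide can equilibrate through the open formyl acid; it is therefore set and carried as a PMB (4-methoxybenzyl) acetal and freed only in the last step without breaking a bond at C3, and the target is to be kept cold, neutral and aprotic.

Step 1
Reactants: 1 decanal; 2 1-(triphenyl-λ5-phosphanylidene)propan-2-one
Product: 3 (3E)-tridec-3-en-2-one
Conditions: toluene, 80 °C
Reagents that add atoms: none
Why: Wittig olefination with the acyl-stabilised ylide should give the E-enone selectively.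

Step 2
Reactants: 3 (3E)-tridec-3-en-2-one; 4 4-bromo-2,6-dimethoxybenzaldehyde
Product: 6 (4E)-1-(4-bromo-2,6-dimethoxyphenyl)-1-hydroxytetradec-4-en-3-one (racemic), via lithium dienolate 5 (not isolated)
Conditions: LiN(iPr)2, THF, −78 °C; then 4, −78 °C; AcOH quench
Reagents that add atoms: none
Why: Directed aldol addition: kinetic deprotonation of 3 at the methyl group gives the cross-conjugated lithium dienolate, which should add to the non-enolisable aldehyde 4 at low temperature; the carbinol centre forms as a racemate and is removed in step 3.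

Step 3
Reactants: 6 (4E)-1-(4-bromo-2,6-dimethoxyphenyl)-1-hydroxytetradec-4-en-3-one
Product: 7 (4E)-1-(4-bromo-2,6-dimethoxyphenyl)tetradec-4-en-3-one
Conditions: Et3SiH, TFA, CH2Cl2, 0 °C
Reagents that add atoms: none
Why: Ionic hydrogenation (reductive deoxygenation): acid ionises the benzylic alcohol to a cation stabilised by two ortho methoxy groups, which takes hydride from the silane, while the electron-poor alkyl enone is not reduced.

Step 4
Reactants: 7 (4E)-1-(4-bromo-2,6-dimethoxyphenyl)tetradec-4-en-3-one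
Product: 8 6-bromo-2,4-dimethoxy-3-[(4E)-3-oxotetradec-4-en-1-yl]benzaldehyde
Conditions: Cl2CHOMe, TiCl4, CH2Cl2, −78 to 0 °C; then H2O
Reagents that add atoms: dichloromethyl methyl ether ClC(Cl)OC; water O
Why: Rieche formylation: the two free ring positions of 7 are equivalent, each ortho to one and para to the other methoxy group, and the first formyl group deactivates the ring against a second substitution.

Step 5
Reactants: 8 6-bromo-2,4-dimethoxy-3-[(4E)-3-oxotetradec-4-en-1-yl]benzaldehyde
Product: 9 6-bromo-2,4-dimethoxy-3-[(4E)-3-oxotetradec-4-en-1-yl]benzoic acid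
Conditions: NaClO2, NaH2PO4, 2-methyl-2-butene, t-BuOH/H2O, 20 °C
Reagents that add atoms: sodium chlorite [Na+].[O-]Cl=O
Why: Pinnick oxidation converts the hindered aryl aldehyde into the acid while the alkene scavenger removes HOCl, so the enone and the electron-rich ring are not chlorinated.

Step 6
Reactants: 9 6-bromo-2,4-dimethoxy-3-[(4E)-3-oxotetradec-4-en-1-yl]benzoic acid
Product: 10 2-bromo-3-formyl-4,6-dimethoxy-5-[(4E)-3-oxotetradec-4-en-1-yl]benzoic acid
Conditions: Cl2CHOMe (excess), TiCl4, CH2Cl2, −20 to 20 °C; aq. NaHCO3, then dilute HCl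
Reagents that add atoms: dichloromethyl methyl ether ClC(Cl)OC; water O
Why: Second Rieche formylation at the only remaining ring C–H, which is ortho and para to the two methoxy groups and only meta to the carboxyl group; any aroyl chloride formed from the acid is hydrolysed in the basic work-up.

Step 7
Reactants: 10 2-bromo-3-formyl-4,6-dimethoxy-5-[(4E)-3-oxotetradec-4-en-1-yl]benzoic acid
Product: 11 2-bromo-3-formyl-4,6-dihydroxy-5-[(4E)-3-oxotetradec-4-en-1-yl]benzoic acid
Conditions: BCl3, CH2Cl2, −78 to 0 °C; then H2O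
Reagents that add atoms: none
Why: Chelation-assisted aryl methyl ether cleavage: each methoxy group is ortho to a carbonyl group (formyl or carboxyl), so BCl3 should remove both methyl groups at low temperature without touching the enone or the aryl bromide.

Step 8
Reactants: 11 2-bromo-3-formyl-4,6-dihydroxy-5-[(4E)-3-oxotetradec-4-en-1-yl]benzoic acid; 12 4-methoxybenzyl alcohol; 13 ethyl glyoxylate
Product: 15 2-ethoxy-1-[(4-methoxybenzyl)oxy]-2-oxoethyl 2-bromo-3-formyl-4,6-dihydroxy-5-[(4E)-3-oxotetradec-4-en-1-yl]benzoate (racemic at the acylal carbon), via ethyl glyoxylate PMB hemiacetal 14 (not isolated)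
Conditions: 12 + 13, toluene, 20 °C; then 11, PPh3, DIAD, THF, 0 °C
Reagents that add atoms: none
Why: Mitsunobu esterification of a hemiacetal hydroxyl, as in the anomeric acylation of lactols: the carboxylic acid, far more acidic than the two chelated phenols, is the pronucleophile, and the acylal carbon forms as a racemate that is erased in step 11.

Step 9
Reactants: 15 2-ethoxy-1-[(4-methoxybenzyl)oxy]-2-oxoethyl 2-bromo-3-formyl-4,6-dihydroxy-5-[(4E)-3-oxotetradec-4-en-1-yl]benzoate
Product: 16 2-ethoxy-1-[(4-methoxybenzyl)oxy]-2-oxoethyl 2-bromo-3-formyl-4,6-bis[(4-methoxybenzyl)oxy]-5-[(4E)-3-oxotetradec-4-en-1-yl]benzoate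
Conditions: PMBCl, K2CO3, Bu4NI (cat.), DMF, 40 °C
Reagents that add atoms: 4-methoxybenzyl chloride COc1ccc(CCl)cc1
Why: Williamson etherification of the two chelated phenols, whose O–H bonds would otherwise be hydrogen-atom donors towards the radical of step 11; carbonate has no other site of attack in 15.

Step 10
Reactants: 16 2-ethoxy-1-[(4-methoxybenzyl)oxy]-2-oxoethyl 2-bromo-3-formyl-4,6-bis[(4-methoxybenzyl)oxy]-5-[(4E)-3-oxotetradec-4-en-1-yl]benzoate
Product: 17 2-{[2-bromo-3-formyl-4,6-bis[(4-methoxybenzyl)oxy]-5-[(4E)-3-oxotetradec-4-en-1-yl]benzoyl]oxy}-2-[(4-methoxybenzyl)oxy]acetic acid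
Conditions: Me3SnOH, ClCH2CH2Cl, 70 °C; then 5% HCl wash
Reagents that add atoms: trimethyltin hydroxide C[Sn](C)(C)O
Why: Trimethyltin hydroxide ester hydrolysis is selective for the unhindered ethyl ester activated by two α-oxygen atoms, while the aroyl ester is shielded by its two ortho substituents.

Step 11
Reactants: 17 2-{[2-bromo-3-formyl-4,6-bis[(4-methoxybenzyl)oxy]-5-[(4E)-3-oxotetradec-4-en-1-yl]benzoyl]oxy}-2-[(4-methoxybenzyl)oxy]acetic acid
Product: 18 (3R)-3,5,7-tris[(4-methoxybenzyl)oxy]-1-oxo-6-[(4E)-3-oxotetradec-4-en-1-yl]-1,3-dihydro-2-benzofuran-4-carbaldehyde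
Conditions: NiCl2(dme) (10 mol%), chiral cyano-bis(oxazoline) ligand 2,2-bis(4-benzyl-4,5-dihydro-1,3-oxazol-2-yl)acetonitrile (12 mol%, antipode chosen for the 3R acetal), Ir[dF(CF3)ppy]2(dtbbpy)PF6 (1 mol%), Cs2CO3, DME/DMSO, 0.01 M, blue LEDs, 20 °C
Reagents that add atoms: none
Why: Proposed new method: the photoexcited iridium complex should oxidise the carboxylate of 17, loss of CO2 gives the α-acyloxy-α-alkoxy radical at the future C3, zerovalent nickel inserts into the C3a–Br bond, and radical capture at nickel followed by C(sp2)–C(sp3) reductive elimination forms the C3a–C3 bond. The closest known reaction type is the nickel/photoredox decarboxylative arylation of α-oxy and α-amino acids with aryl halides, whose enantioselective form with chiral bis(oxazoline)–nickel is known for α-amino acids in the intermolecular sense but not for an acylal-type radical or for ring closure. The five-membered lactone ring closes by reductive elimination from a six-membered nickelacycle, the counterpart of a 5-exo closure of the tether carbon onto the metalated aryl carbon. The C3 stereocentre is set by the chiral ligand on nickel in a stereoablative way: the racemic acylal carbon of 17 becomes a planar radical, reversible radical capture lets the ligand choose the diastereomeric trivalent nickel alkyl aryl species that eliminates to the 3R acetal, and the ligand antipode is to be fixed in the first run. The step needs ring closure to outrun protodecarboxylation and radical addition to the enone, which the proximity of the ortho aryl–nickel centre and 0.01 M dilution should secure, and it needs site fidelity, which the single C–Br bond and the PMB-capped phenols (no O–H donors) provide.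

Step 12
Reactants: 18 (3R)-3,5,7-tris[(4-methoxybenzyl)oxy]-1-oxo-6-[(4E)-3-oxotetradec-4-en-1-yl]-1,3-dihydro-2-benzofuran-4-carbaldehyde
Product: 19 (3R)-3,5,7-trihydroxy-1-oxo-6-[(4E)-3-oxotetradec-4-en-1-yl]-1,3-dihydro-2-benzofuran-4-carbaldehyde
Conditions: DDQ, CH2Cl2/H2O (20:1), 0 °C
Reagents that add atoms: none
Why: Oxidative PMB cleavage: DDQ abstracts hydride from each anisyl CH2, water adds to the resulting oxocarbenium ion and the hemiacetal collapses to 4-methoxybenzaldehyde, so no bond at C3 is broken and the 3R configuration set in step 11 is kept.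

Compound list
1 | decanal | CCCCCCCCCC=O | starting material
2 | 1-(triphenyl-λ5-phosphanylidene)propan-2-one | CC(=O)C=P(c1ccccc1)(c1ccccc1)c1ccccc1 | starting material
3 | (3E)-tridec-3-en-2-one | CCCCCCCCC/C=C/C(C)=O | intermediate
4 | 4-bromo-2,6-dimethoxybenzaldehyde | COc1cc(Br)cc(OC)c1C=O | starting material
5 | lithium (3E)-trideca-1,3-dien-2-olate | [Li]OC(=C)/C=C/CCCCCCCCC | intermediate
6 | (4E)-1-(4-bromo-2,6-dimethoxyphenyl)-1-hydroxytetradec-4-en-3-one (racemic) | CCCCCCCCC/C=C/C(=O)CC(O)c1c(OC)cc(Br)cc1OC | intermediate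
7 | (4E)-1-(4-bromo-2,6-dimethoxyphenyl)tetradec-4-en-3-one | CCCCCCCCC/C=C/C(=O)CCc1c(OC)cc(Br)cc1OC | intermediate
8 | 6-bromo-2,4-dimethoxy-3-[(4E)-3-oxotetradec-4-en-1-yl]benzaldehyde | CCCCCCCCC/C=C/C(=O)CCc1c(OC)cc(Br)c(C=O)c1OC | intermediate
9 | 6-bromo-2,4-dimethoxy-3-[(4E)-3-oxotetradec-4-en-1-yl]benzoic acid | CCCCCCCCC/C=C/C(=O)CCc1c(OC)cc(Br)c(C(=O)O)c1OC | intermediate
10 | 2-bromo-3-formyl-4,6-dimethoxy-5-[(4E)-3-oxotetradec-4-en-1-yl]benzoic acid | CCCCCCCCC/C=C/C(=O)CCc1c(OC)c(C=O)c(Br)c(C(=O)O)c1OC | intermediate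
11 | 2-bromo-3-formyl-4,6-dihydroxy-5-[(4E)-3-oxotetradec-4-en-1-yl]benzoic acid | CCCCCCCCC/C=C/C(=O)CCc1c(O)c(C=O)c(Br)c(C(=O)O)c1O | intermediate
12 | 4-methoxybenzyl alcohol | COc1ccc(CO)cc1 | starting material
13 | ethyl glyoxylate | CCOC(=O)C=O | starting material
14 | ethyl 2-hydroxy-2-[(4-methoxybenzyl)oxy]acetate (racemic) | CCOC(=O)C(O)OCc1ccc(OC)cc1 | intermediate
15 | 2-ethoxy-1-[(4-methoxybenzyl)oxy]-2-oxoethyl 2-bromo-3-formyl-4,6-dihydroxy-5-[(4E)-3-oxotetradec-4-en-1-yl]benzoate (racemic) | CCCCCCCCC/C=C/C(=O)CCc1c(O)c(C=O)c(Br)c(C(=O)OC(OCc2ccc(OC)cc2)C(=O)OCC)c1O | intermediate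
16 | 2-ethoxy-1-[(4-methoxybenzyl)oxy]-2-oxoethyl 2-bromo-3-formyl-4,6-bis[(4-methoxybenzyl)oxy]-5-[(4E)-3-oxotetradec-4-en-1-yl]benzoate (racemic) | CCCCCCCCC/C=C/C(=O)CCc1c(OCc2ccc(OC)cc2)c(C=O)c(Br)c(C(=O)OC(OCc2ccc(OC)cc2)C(=O)OCC)c1OCc1ccc(OC)cc1 | intermediate
17 | 2-{[2-bromo-3-formyl-4,6-bis[(4-methoxybenzyl)oxy]-5-[(4E)-3-oxotetradec-4-en-1-yl]benzoyl]oxy}-2-[(4-methoxybenzyl)oxy]acetic acid (racemic) | CCCCCCCCC/C=C/C(=O)CCc1c(OCc2ccc(OC)cc2)c(C=O)c(Br)c(C(=O)OC(OCc2ccc(OC)cc2)C(=O)O)c1OCc1ccc(OC)cc1 | intermediate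
18 | (3R)-3,5,7-tris[(4-methoxybenzyl)oxy]-1-oxo-6-[(4E)-3-oxotetradec-4-en-1-yl]-1,3-dihydro-2-benzofuran-4-carbaldehyde | CCCCCCCCC/C=C/C(=O)CCc1c(OCc2ccc(OC)cc2)c(C=O)c2c(c1OCc1ccc(OC)cc1)C(=O)O[C@H]2OCc1ccc(OC)cc1 | intermediate
19 | (3R)-3,5,7-trihydroxy-1-oxo-6-[(4E)-3-oxotetradec-4-en-1-yl]-1,3-dihydro-2-benzofuran-4-carbaldehyde | CCCCCCCCC/C=C/C(=O)CCc1c(O)c(C=O)c2c(c1O)C(=O)O[C@H]2O | target

Total step count: 12. Longest linear sequence: 12 steps (from 1 through 3 to 19; 11 steps from 4).

Steps most likely to fail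

Step 11 (Proposed new method). Oxidative addition at the doubly ortho-substituted C–Br bond may be slow, and the ester must rotate into its less favoured conformation before the tether carbon can reach nickel. Protodecarboxylation, addition of the radical to the enone, photosensitised E/Z isomerisation of the enone or poor facial control at nickel may then compete. The fallback uses known chemistry, sets out from 11 and comes back at 18. Exhaustive alkylation of 11 (PMBCl, K2CO3, DMF) would give 4-methoxybenzyl 2-bromo-3-formyl-4,6-bis[(4-methoxybenzyl)oxy]-5-[(4E)-3-oxotetradec-4-en-1-yl]benzoate F1. Palladium-catalysed reductive carbonylation of its aryl bromide (Pd(OAc)2, di(1-adamantyl)-n-butylphosphine, CO/H2, TMEDA, toluene, 100 °C) would give 4-methoxybenzyl 2,3-diformyl-4,6-bis[(4-methoxybenzyl)oxy]-5-[(4E)-3-oxotetradec-4-en-1-yl]benzoate F2. Catalytic K2CO3 with a trace of 4-methoxybenzyl alcohol would isomerise this normal ester to the pseudo-ester (alkoxide addition to the new formyl group, lactonisation, loss of alkoxide), racemic 3,5,7-tris[(4-methoxybenzyl)oxy]-1-oxo-6-[(4E)-3-oxotetradec-4-en-1-yl]-1,3-dihydro-2-benzofuran-4-carbaldehyde F3. Preparative chromatography on a chiral stationary phase would then deliver 18.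

Step 12. The free hemiacylal may lose its configuration by ring–chain tautomerism while the two slowly reacting aryl PMB ethers are still being cleaved, and prolonged contact with DDQ may oxidise the product. The fallback sets out from 15 and comes back at 19; the phenols stay unprotected, so only the fast-reacting acetal PMB group has to be removed at the end. Me3SnOH hydrolysis of 15 would give 2-{[2-bromo-3-formyl-4,6-dihydroxy-5-[(4E)-3-oxotetradec-4-en-1-yl]benzoyl]oxy}-2-[(4-methoxybenzyl)oxy]acetic acid F4. The conditions of step 11 with K2HPO4 as base (the chelated phenols stay protonated) would give (3R)-5,7-dihydroxy-3-[(4-methoxybenzyl)oxy]-1-oxo-6-[(4E)-3-oxotetradec-4-en-1-yl]-1,3-dihydro-2-benzofuran-4-carbaldehyde F5. One short treatment with DDQ (1.2 equiv, −10 °C) would give 19.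

Step 8. The hemiacetal may revert to alcohol and aldehyde under the redox-condensation conditions, so that formation of the 4-methoxybenzyl ester or betaine–aldehyde adducts competes with acylal formation. The fallback sets out from 14 and comes back at 15. SOCl2/pyridine (CH2Cl2, −20 °C) would convert 14 into ethyl 2-chloro-2-[(4-methoxybenzyl)oxy]acetate F6. The carboxylate of 11 (KHCO3, DMF, 0 °C) would then be O-alkylated with it to give 15, the known alkylation of carboxylates by α-chloro ethers.

Further compounds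
F1 | step 11 | 4-methoxybenzyl 2-bromo-3-formyl-4,6-bis[(4-methoxybenzyl)oxy]-5-[(4E)-3-oxotetradec-4-en-1-yl]benzoate | CCCCCCCCC/C=C/C(=O)CCc1c(OCc2ccc(OC)cc2)c(C=O)c(Br)c(C(=O)OCc2ccc(OC)cc2)c1OCc1ccc(OC)cc1
F2 | step 11 | 4-methoxybenzyl 2,3-diformyl-4,6-bis[(4-methoxybenzyl)oxy]-5-[(4E)-3-oxotetradec-4-en-1-yl]benzoate | CCCCCCCCC/C=C/C(=O)CCc1c(OCc2ccc(OC)cc2)c(C=O)c(C=O)c(C(=O)OCc2ccc(OC)cc2)c1OCc1ccc(OC)cc1
F3 | step 11 | racemic 3,5,7-tris[(4-methoxybenzyl)oxy]-1-oxo-6-[(4E)-3-oxotetradec-4-en-1-yl]-1,3-dihydro-2-benzofuran-4-carbaldehyde | CCCCCCCCC/C=C/C(=O)CCc1c(OCc2ccc(OC)cc2)c(C=O)c2c(c1OCc1ccc(OC)cc1)C(=O)OC2OCc1ccc(OC)cc1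
F4 | step 12 | 2-{[2-bromo-3-formyl-4,6-dihydroxy-5-[(4E)-3-oxotetradec-4-en-1-yl]benzoyl]oxy}-2-[(4-methoxybenzyl)oxy]acetic acid | CCCCCCCCC/C=C/C(=O)CCc1c(O)c(C=O)c(Br)c(C(=O)OC(OCc2ccc(OC)cc2)C(=O)O)c1O
F5 | step 12 | (3R)-5,7-dihydroxy-3-[(4-methoxybenzyl)oxy]-1-oxo-6-[(4E)-3-oxotetradec-4-en-1-yl]-1,3-dihydro-2-benzofuran-4-carbaldehyde | CCCCCCCCC/C=C/C(=O)CCc1c(O)c(C=O)c2c(c1O)C(=O)O[C@H]2OCc1ccc(OC)cc1
F6 | step 8 | ethyl 2-chloro-2-[(4-methoxybenzyl)oxy]acetate | CCOC(=O)C(Cl)OCc1ccc(OC)cc1
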